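**Retrosynthetic overview**

1. The target is reached from the macrocyclic C7' ketone by BBr3 removal of three methyl ethers, then (S)-selective transfer hydrogenation of C7' as the last step.
2. Key disconnection: the aryl ether bond between the ring A oxygen and the ring B carbon para to C7'. With C7' as a ketone, that ring B carbon (bearing F) is an SNAr electrophile, so the ring A phenoxide closes the 18-membered macrocycle, the only ring made in the route.
3. The seco phenol/4-fluorophenyl ketone comes from hydrogenation of a diarylalkyne, made by Sonogashira coupling of a ring D bromide with unprotected 5-ethynyl-2,3-dimethoxyphenol (ring A).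
4. The ring D bromo ketone comes from oxidation of the carbinol formed by 4-fluorophenyl Grignard addition (ring B) to the ring C arylacetaldehyde; that aldehyde comes from one-carbon homologation of the C–D ether aldehyde, made by SNAr of 3-bromophenol on 2-fluoro-3-methoxybenzaldehyde.
5. Order: C–D ether, then ring B, then ring A, then the macrocycle; the only protecting groups are the three methyl ethers already present in the purchased rings.

Key step: step 8

Remark: ring A is the dihydroxylated ring, B the para-phenylene, C the 1,2,3-trisubstituted ring carrying C8' (the CH2 next to the carbinol C7'), D the meta-phenylene. C7' of the given SMILES is (S) (OH > ring B > C8' > H). 4-Fluorophenylmagnesium bromide is taken as a purchased THF solution.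

Step 1
Reactants: 1 2-fluoro-3-methoxybenzaldehyde; 2 3-bromophenol
Product: 3 2-(3-bromophenoxy)-3-methoxybenzaldehyde
Conditions: K2CO3, DMAc, 130 °C
Reagents that add atoms: none
Why: SNAr, in which the ortho formyl group stabilises the Meisenheimer anion so that the phenoxide should displace the fluoride despite the flanking methoxy group, while the aldehyde and the aryl bromide are inert to carbonate.

Step 2
Reactants: 3 2-(3-bromophenoxy)-3-methoxybenzaldehyde
Product: 5 2-[2-(3-bromophenoxy)-3-methoxyphenyl]acetaldehyde, via methyl enol ether 4 (not isolated)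
Conditions: MeOCH2PPh3Cl, KOtBu, THF, 0 °C to rt; then 2 M aq. HCl, 50 °C, same flask
Reagents that add atoms: (methoxymethyl)triphenylphosphonium chloride, COC[P+](c1ccccc1)(c1ccccc1)c1ccccc1.[Cl-]; water, O
Why: Wittig methoxymethylenation followed by acid hydrolysis of the enol ether is the standard one-carbon homologation of an aryl aldehyde to the arylacetaldehyde, and the aryl bromide and the ethers should not be touched.

Step 3
Reactants: 5 2-[2-(3-bromophenoxy)-3-methoxyphenyl]acetaldehyde; 6 4-fluorophenylmagnesium bromide
Product: 7 rac-2-[2-(3-bromophenoxy)-3-methoxyphenyl]-1-(4-fluorophenyl)ethan-1-ol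
Conditions: THF, −78 to 0 °C; aq. NH4Cl work-up
Reagents that add atoms: none
Why: Grignard 1,2-addition to the aldehyde at low temperature, where the aryl bromide does not exchange with an arylmagnesium bromide; the carbinol centre forms racemic and is erased in step 4.

Step 4
Reactants: 7 rac-2-[2-(3-bromophenoxy)-3-methoxyphenyl]-1-(4-fluorophenyl)ethan-1-ol
Product: 8 2-[2-(3-bromophenoxy)-3-methoxyphenyl]-1-(4-fluorophenyl)ethan-1-one
Conditions: Dess–Martin periodinane, CH2Cl2, 0 °C to rt
Reagents that add atoms: none
Why: Dess–Martin oxidation of a secondary benzylic alcohol should give the aryl ketone under neutral conditions without attack at the benzylic CH2.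

Step 5
Reactants: 9 3-hydroxy-4,5-dimethoxybenzaldehyde
Product: 10 5-ethynyl-2,3-dimethoxyphenol
Conditions: Bestmann–Ohira reagent, K2CO3, MeOH, rt
Reagents that add atoms: dimethyl (1-diazo-2-oxopropyl)phosphonate, CC(=O)C(=[N+]=[N-])P(=O)(OC)OC
Why: Seyferth–Gilbert homologation in the Bestmann–Ohira variant should convert the aldehyde into the terminal alkyne, and the meta phenoxide, which is not conjugated with the formyl group, is tolerated.

Step 6
Reactants: 8 2-[2-(3-bromophenoxy)-3-methoxyphenyl]-1-(4-fluorophenyl)ethan-1-one; 10 5-ethynyl-2,3-dimethoxyphenol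
Product: 11 1-(4-fluorophenyl)-2-[2-[3-[(3-hydroxy-4,5-dimethoxyphenyl)ethynyl]phenoxy]-3-methoxyphenyl]ethan-1-one
Conditions: Pd(PPh3)2Cl2 (cat.), CuI (cat.), Et3N, DMF, 70 °C, degassed
Reagents that add atoms: none
Why: Sonogashira coupling of the aryl bromide with the terminal alkyne should proceed with the free phenol in place, since the amine base is too weak to start SNAr at the fluoro ketone or condensation at C8'.

Step 7
Reactants: 11 1-(4-fluorophenyl)-2-[2-[3-[(3-hydroxy-4,5-dimethoxyphenyl)ethynyl]phenoxy]-3-methoxyphenyl]ethan-1-one
Product: 12 1-(4-fluorophenyl)-2-[2-[3-[2-(3-hydroxy-4,5-dimethoxyphenyl)ethyl]phenoxy]-3-methoxyphenyl]ethan-1-one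
Conditions: H2 (1 atm), 10% Pd/C, EtOAc, rt, stopped after uptake of 2 equiv
Reagents that add atoms: none
Why: Heterogeneous catalytic hydrogenation should reduce the diarylalkyne fully to the CH2–CH2 bridge well before the aryl ketone or the C–F bond react in a neutral, non-protic solvent.

Step 8
Reactants: 12 1-(4-fluorophenyl)-2-[2-[3-[2-(3-hydroxy-4,5-dimethoxyphenyl)ethyl]phenoxy]-3-methoxyphenyl]ethan-1-one
Product: 13 macrocyclic ketone trimethyl ether (18-membered ring, C7' ketone, two OMe on ring A and one on ring C)
Conditions: K2CO3, DMSO (degassed), 120 °C, syringe-pump addition to 2 mM, Ar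
Reagents that add atoms: none
Why: Carbonate generates the ring A phenoxide, which adds to the fluorine-bearing ring B carbon para to the C7' carbonyl to give a Meisenheimer anion delocalised onto the ketone oxygen, and loss of fluoride restores the arene (addition–elimination SNAr). The closest known reaction type is intramolecular SNAr macro-etherification of a phenoxide onto a carbonyl-activated fluoroarene, whose intermolecular form is the bond-forming step of poly(aryl ether ketone) synthesis. The one new ring is the 18-membered macrocycle, closed end to end by O–C(aryl) bond formation, with the oxygen approaching perpendicular to ring B so that the pyramidalised Meisenheimer carbon relieves the demand on the para-phenylene in the transition state. No stereocentre is formed. The step needs O-arylation by the phenoxide in preference to reactions of the C8' enolate, and ring closure in preference to oligomerisation: the enolate cannot reach the fluorine of its own ring B and its formation switches off the activation of that ring, so it should only be a resting state that returns to the phenoxide by proton transfer, while its intermolecular C-arylation and aldol reactions, like oligomer formation, are second order and are held back by the 2 mM concentration. All other phenols are methyl ethers and the molecule holds a single activated fluoride, so no other site competes, and oxygen is excluded to prevent oxidation of the enolate at C8'.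

Step 9
Reactants: 13 macrocyclic ketone trimethyl ether
Product: 14 macrocyclic ketone triphenol
Conditions: BBr3 (excess), CH2Cl2, −78 °C to rt; then H2O
Reagents that add atoms: none
Why: BBr3 cleavage of aryl methyl ethers (O-complexation, then bromide attack at methyl) should spare the diaryl ethers and the ketone, and it is placed before the reduction because the para-aryloxy benzylic carbinol of the target would ionise under BBr3.

Step 10
Reactants: 14 macrocyclic ketone triphenol
Product: 15 target, (S)-C7' carbinol
Conditions: RuCl[(S,S)-TsDPEN](p-cymene) (cat.), HCO2H/Et3N (5:2), DMF, 30 °C, degassed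
Reagents that add atoms: none
Why: Noyori–Ikariya asymmetric transfer hydrogenation, in which the (S,S)-TsDPEN–Ru hydride transfers H through a six-membered outer-sphere transition state with a CH/π contact between the p-cymene ligand and ring B, so that hydride should reach the Re face of C7' and give the (S)-carbinol, as the same catalyst gives (S)-1-arylethanols from aryl alkyl ketones; the acidic formate medium tolerates free phenols and makes the reduction irreversible.

**Compound list**

1 | 2-fluoro-3-methoxybenzaldehyde | COc1cccc(C=O)c1F | starting material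
2 | 3-bromophenol | Oc1cccc(Br)c1 | starting material
3 | 2-(3-bromophenoxy)-3-methoxybenzaldehyde | COc1cccc(C=O)c1Oc1cccc(Br)c1 | intermediate
4 | 1-(3-bromophenoxy)-2-methoxy-6-(2-methoxyethenyl)benzene, E/Z mixture | COC=Cc1cccc(OC)c1Oc1cccc(Br)c1 | intermediate (not isolated)
5 | 2-[2-(3-bromophenoxy)-3-methoxyphenyl]acetaldehyde | COc1cccc(CC=O)c1Oc1cccc(Br)c1 | intermediate
6 | 4-fluorophenylmagnesium bromide | Fc1ccc([Mg]Br)cc1 | starting material
7 | rac-2-[2-(3-bromophenoxy)-3-methoxyphenyl]-1-(4-fluorophenyl)ethan-1-ol | COc1cccc(CC(O)c2ccc(F)cc2)c1Oc1cccc(Br)c1 | intermediate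
8 | 2-[2-(3-bromophenoxy)-3-methoxyphenyl]-1-(4-fluorophenyl)ethan-1-one | COc1cccc(CC(=O)c2ccc(F)cc2)c1Oc1cccc(Br)c1 | intermediate
9 | 3-hydroxy-4,5-dimethoxybenzaldehyde | COc1cc(C=O)cc(O)c1OC | starting material
10 | 5-ethynyl-2,3-dimethoxyphenol | COc1cc(C#C)cc(O)c1OC | intermediate
11 | 1-(4-fluorophenyl)-2-[2-[3-[(3-hydroxy-4,5-dimethoxyphenyl)ethynyl]phenoxy]-3-methoxyphenyl]ethan-1-one | COc1cc(C#Cc2cccc(Oc3c(OC)cccc3CC(=O)c3ccc(F)cc3)c2)cc(O)c1OC | intermediate
12 | 1-(4-fluorophenyl)-2-[2-[3-[2-(3-hydroxy-4,5-dimethoxyphenyl)ethyl]phenoxy]-3-methoxyphenyl]ethan-1-one (seco ring A phenol) | COc1cc(CCc2cccc(Oc3c(OC)cccc3CC(=O)c3ccc(F)cc3)c2)cc(O)c1OC | intermediate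
13 | macrocyclic ketone trimethyl ether (18-membered ring; ring A O bonded to ring B para to the C7' ketone) | COc1cc2cc(c1OC)Oc1ccc(cc1)C(=O)Cc1cccc(OC)c1Oc1cccc(c1)CC2 | intermediate
14 | macrocyclic ketone triphenol | Oc1cc2cc(c1O)Oc1ccc(cc1)C(=O)Cc1cccc(O)c1Oc1cccc(c1)CC2 | intermediate
15 | CNP0356934.1, (S)-C7' carbinol | Oc1cc2cc(c1O)Oc1ccc(cc1)[C@@H](O)Cc1cccc(O)c1Oc1cccc(c1)CC2 | target

**Step count**

Total: 10 steps. Longest linear sequence: 9 steps (steps 1–4 and 6–10, from 1 to 15).

**Steps most likely to fail**

Step 8. Intermolecular etherification to oligomers, and condensation through the C8' enolate, may outrun the slow closure of the 18-membered ring. The fallback sets out from 9 and 8 and comes back at 13. It forms the A–B ether between two separate molecules, where no dilution is needed, and closes the macrocycle at the ring A–ring D two-carbon bridge by a Heck reaction. Wittig methylenation of 9 (Ph3PCH3Br, KOtBu, THF) would give 5-ethenyl-2,3-dimethoxyphenol F1. SNAr of F1 with 8 (K2CO3, DMSO, 100 °C, 0.3 M) would give the open-chain ether 2-[2-(3-bromophenoxy)-3-methoxyphenyl]-1-[4-(5-ethenyl-2,3-dimethoxyphenoxy)phenyl]ethan-1-one F2. Intramolecular Heck macrocyclisation (Pd(OAc)2, P(o-tol)3, Et3N, DMF, 100 °C, 2 mM) would give the macrocyclic (E)-stilbene ketone trimethyl ether F3, and hydrogenation (H2, Pd/C, EtOAc) would give 13.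

Step 10. Binding of the free catechol to ruthenium may stop catalyst turnover, or facial discrimination between ring B and the bulky C8' benzyl group may be insufficient. The fallback sets out from 14 and comes back at 15. Silylation (TBSCl, imidazole, DMF) would give the tris(tert-butyldimethylsilyl) ether of the macrocyclic ketone F4. Corey–Bakshi–Shibata reduction ((R)-Me-CBS cat., BH3·SMe2, THF, −20 °C), with ring B as the large group, would give the (S)-carbinol tris(tert-butyldimethylsilyl) ether F5. Desilylation (Et3N·3HF, THF, rt) would give 15.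

Step 3. Deprotonation of the doubly activated CH2 of the arylacetaldehyde by the Grignard reagent, followed by aldol self-condensation, may compete with 1,2-addition. The fallback sets out from 5 and comes back at 8, and it makes step 4 unnecessary. Pinnick oxidation (NaClO2, NaH2PO4, 2-methyl-2-butene, t-BuOH/H2O) would give 2-[2-(3-bromophenoxy)-3-methoxyphenyl]acetic acid F6. Amide coupling (MeNHOMe·HCl, EDC·HCl, HOBt, iPr2NEt, CH2Cl2) would give 2-[2-(3-bromophenoxy)-3-methoxyphenyl]-N-methoxy-N-methylacetamide F7. Acyl substitution with 6 (THF, 0 °C), through the stable magnesium chelate of the Weinreb amide, would give 8 directly.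

**Further compounds**

F1 | step 8 | 5-ethenyl-2,3-dimethoxyphenol | COc1cc(C=C)cc(O)c1OC
F2 | step 8 | 2-[2-(3-bromophenoxy)-3-methoxyphenyl]-1-[4-(5-ethenyl-2,3-dimethoxyphenoxy)phenyl]ethan-1-one | COc1cc(C=C)cc(Oc2ccc(cc2)C(=O)Cc2cccc(OC)c2Oc2cccc(Br)c2)c1OC
F3 | step 8 | macrocyclic (E)-stilbene ketone trimethyl ether (13 with CH=CH in place of the CH2–CH2 bridge) | COc1cc2cc(c1OC)Oc1ccc(cc1)C(=O)Cc1cccc(OC)c1Oc1cccc(c1)/C=C/2
F4 | step 10 | tris(tert-butyldimethylsilyl) ether of the macrocyclic ketone | CC(C)(C)[Si](C)(C)Oc1cc2cc(c1O[Si](C)(C)C(C)(C)C)Oc1ccc(cc1)C(=O)Cc1cccc(O[Si](C)(C)C(C)(C)C)c1Oc1cccc(c1)CC2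
F5 | step 10 | (S)-carbinol tris(tert-butyldimethylsilyl) ether | CC(C)(C)[Si](C)(C)Oc1cc2cc(c1O[Si](C)(C)C(C)(C)C)Oc1ccc(cc1)[C@@H](O)Cc1cccc(O[Si](C)(C)C(C)(C)C)c1Oc1cccc(c1)CC2
F6 | step 3 | 2-[2-(3-bromophenoxy)-3-methoxyphenyl]acetic acid | COc1cccc(CC(=O)O)c1Oc1cccc(Br)c1
F7 | step 3 | 2-[2-(3-bromophenoxy)-3-methoxyphenyl]-N-methoxy-N-methylacetamide | COc1cccc(CC(=O)N(C)OC)c1Oc1cccc(Br)c1
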